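## Retrosynthetic overview

1. The ring A–CH=CH bond is cut last: an E-selective Heck reaction joins 6-bromo-7-methoxycoumarin to a vinyl group on C1. The lactone of ring B is closed just before, from a masked salicylaldehyde carried on the C6 aryl group.
2. C6–aryl and C4–CH3 go back to a 4,4-disubstituted cyclohex-2-enone: aryl cuprate addition at C6 anti to CH2OSi, triflation of the enolate, Negishi methylation.
3. The strategy rests on the cyclohexene (C1 quaternary with CH3 and styryl; C2, C3 CH2; C4 C–CH3; C5 =CH; C6 CH–ring B). C1 lies between C2–C3–C4 and C6=C5, the skeleton of a cyclohex-2-enone with C4 as carbonyl carbon, C5=C6 as enone alkene and C1 as the disubstituted γ-carbon.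
4. That enone comes from an amine-catalysed asymmetric Michael–aldol annulation of methyl 2-methyl-3-oxopropanoate with but-3-en-2-one (C1–C2, then C5=C6).
5. Ring order: cyclohexene (step 2), lactone of ring A coumarin (step 9, on the fragment), lactone of ring B coumarin (step 16).

Key step: step 2

Assumption: the sense of induction in step 2 is assigned by analogy; the quinine-derived primary amine is written as the catalyst giving (S)-7, and its pseudoenantiomer (9-amino-9-deoxy-epi-quinidine) would be used if the antipode predominates.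

Abbreviation: ArB = 5-(1,3-dioxolan-2-yl)-2-methoxy-4-(methoxymethoxy)phenyl, the masked form of ring B.

## Route

Step 1
Reactants: 1 methyl propanoate; 2 methyl formate
Product: 3 methyl 2-methyl-3-oxopropanoate (racemic, aldehyde/enol mixture, used fresh)
Conditions: NaH, cat. MeOH, THF, 0 °C → rt; then cold aq. HCl
Reagents that add atoms: none
Why: Crossed Claisen condensation, in which the enolate of 1 attacks the non-enolisable and more electrophilic formate and the product is drained off as its stabilised sodium enolate; the α-carbon is racemic and enolisable, so no stereocentre of consequence is set.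

Step 2
Reactants: 3 methyl 2-methyl-3-oxopropanoate; 4 but-3-en-2-one
Product: 7 methyl (1S)-1-methyl-4-oxocyclohex-2-ene-1-carboxylate, via keto aldehyde 5 (not isolated), via aldol 6 (not isolated)
Conditions: 9-amino-9-deoxy-epi-quinine (10 mol%), CF3CO2H (20 mol%), toluene, 0 °C → rt; then 60 °C
Reagents that add atoms: none
Why: The primary amine condenses with the formyl group of 3 to give a secondary enamino ester whose N–H···O=C(ester) hydrogen bond locks the enamine geometry, and its α-carbon adds to the β-carbon of 4 (C1–C2 bond), giving keto aldehyde 5 after hydrolysis; amine and acid then enolise the methyl ketone, whose CH3 carbon attacks the formyl carbon to give aldol 6, and loss of water gives the C5=C6 enone. The closest known reaction type is the amine-catalysed asymmetric Robinson annulation of α-branched aldehydes with vinyl ketones, together with primary-amine-catalysed Michael additions of α-substituted β-keto esters through enamino esters. The six-membered ring closes by a 6-(enolendo)-exo-trig aldol addition followed by dehydration. Quaternary C1 is set in the Michael step by the catalyst, which shields one face of the geometrically fixed enamine, and it cannot epimerise afterwards. The step needs enantioface selection, for which the acid keeps the quinuclidine protonated so that uncatalysed base-mediated addition of the acidic formyl ester is held back, and aldol regioselectivity, which the substrate secures because the formyl group has no α-hydrogen and only the ketone methyl carbon can close a six-membered ring.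

Step 3
Reactants: 7 methyl (1S)-1-methyl-4-oxocyclohex-2-ene-1-carboxylate
Product: 8 (4S)-4-(hydroxymethyl)-4-methylcyclohex-2-en-1-ol (both C1 epimers)
Conditions: LiAlH4, Et2O, 0 °C; H2O, aq. NaOH work-up
Reagents that add atoms: none
Why: Hydride reduction of the ester to the primary alcohol and 1,2-reduction of the enone, whose β-carbon is shielded by the neighbouring quaternary centre; the new carbinol centre is a mixture and is removed in step 4.

Step 4
Reactants: 8 (4S)-4-(hydroxymethyl)-4-methylcyclohex-2-en-1-ol
Product: 9 (4S)-4-(hydroxymethyl)-4-methylcyclohex-2-en-1-one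
Conditions: MnO2 (excess), CH2Cl2, rt
Reagents that add atoms: none
Why: Chemoselective allylic oxidation with MnO2, which leaves the saturated neopentyl primary alcohol untouched; no stereocentre is affected.

Step 5
Reactants: 9 (4S)-4-(hydroxymethyl)-4-methylcyclohex-2-en-1-one
Product: 10 (4S)-4-({[tert-butyl(diphenyl)silyl]oxy}methyl)-4-methylcyclohex-2-en-1-one
Conditions: TBDPSCl, imidazole, DMF, rt
Reagents that add atoms: tert-butyl(chloro)diphenylsilane, CC(C)(C)[Si](Cl)(c1ccccc1)c1ccccc1
Why: Silyl ether formation at the primary alcohol; the bulky group is the steric control element for step 10.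

Step 6
Reactants: 11 2-hydroxy-4-methoxybenzaldehyde
Product: 12 5-bromo-2-hydroxy-4-methoxybenzaldehyde
Conditions: NBS, MeCN, 0 °C → rt
Reagents that add atoms: N-bromosuccinimide, O=C1CCC(=O)N1Br
Why: Electrophilic aromatic bromination para to the hydroxyl and ortho to the methoxy group; the position between the two oxygens is hindered.

Step 7
Reactants: 12 5-bromo-2-hydroxy-4-methoxybenzaldehyde
Product: 13 5-bromo-4-methoxy-2-(methoxymethoxy)benzaldehyde
Conditions: MOMCl, i-Pr2NEt, CH2Cl2, 0 °C → rt
Reagents that add atoms: chloromethyl methyl ether, COCCl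
Why: O-alkylation of the phenol (MOM protection), removing the acidic proton before organometallic chemistry.

Step 8
Reactants: 13 5-bromo-4-methoxy-2-(methoxymethoxy)benzaldehyde
Product: 14 2-[5-bromo-4-methoxy-2-(methoxymethoxy)phenyl]-1,3-dioxolane
Conditions: HOCH2CH2OH, PPTS (cat.), benzene, reflux (Dean–Stark)
Reagents that add atoms: ethane-1,2-diol, OCCO
Why: Acid-catalysed acetalisation driven by azeotropic removal of water; PPTS under anhydrous conditions is mild enough to spare the aryl MOM ether.

Step 9
Reactants: 12 5-bromo-2-hydroxy-4-methoxybenzaldehyde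
Product: 16 6-bromo-7-methoxy-2H-chromen-2-one, via aryl phosphoranylideneacetate 15 (not isolated)
Conditions: Ph3P=C=C=O, toluene, 110 °C
Reagents that add atoms: (triphenylphosphoranylidene)ketene, O=C=C=P(c1ccccc1)(c1ccccc1)c1ccccc1
Why: The phenol adds to the ketenylidene phosphorane to give an ester-stabilised ylide, which closes the lactone ring by intramolecular Wittig reaction with the ortho formyl group; the ring enforces the cis alkene of the coumarin.

Step 10
Reactants: 14 2-[5-bromo-4-methoxy-2-(methoxymethoxy)phenyl]-1,3-dioxolane; 10 (4S)-4-({[tert-butyl(diphenyl)silyl]oxy}methyl)-4-methylcyclohex-2-en-1-one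
Product: 20 (3S,4S)-4-({[tert-butyl(diphenyl)silyl]oxy}methyl)-3-ArB-4-methylcyclohex-1-en-1-yl trifluoromethanesulfonate, via aryllithium 17 (not isolated), via lithium diarylcuprate 18 (not isolated), via lithium enolate 19 (not isolated)
Conditions: 14 (2.2 equiv), t-BuLi (4.4 equiv), Et2O, −78 °C; CuBr·SMe2 (1.1 equiv), −78 → −30 °C; 10, −78 → −10 °C; Comins' reagent in THF, −78 °C → rt
Reagents that add atoms: N-(5-chloropyridin-2-yl)-1,1,1-trifluoro-N-(trifluoromethylsulfonyl)methanesulfonamide (Comins' reagent), FC(F)(F)S(=O)(=O)N(c1ccc(Cl)cn1)S(=O)(=O)C(F)(F)F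
Why: Bromine–lithium exchange, transmetalation to the Gilman cuprate and conjugate addition with axial attack at the β-carbon (C6) on the face opposite the bulky CH2OSi group of the adjacent quaternary carbon, so the aryl group ends cis to CH3 (6S in the cyclohexene numbering); O-sulfonylation of the regiodefined enolate then fixes the double bond at C4=C5 (cuprate addition with enolate trapping).

Step 11
Reactants: 20 the enol triflate
Product: 21 tert-butyl{[(1S,2S)-2-ArB-1,4-dimethylcyclohex-3-en-1-yl]methoxy}diphenylsilane
Conditions: MeZnCl, Pd(PPh3)4 (5 mol%), THF, 50 °C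
Reagents that add atoms: methylzinc chloride, C[Zn]Cl
Why: Negishi cross-coupling of the alkenyl triflate (oxidative addition to zerovalent palladium, transmetalation, reductive elimination) places the C4 methyl with the alkene position retained; no stereocentre is touched.

Step 12
Reactants: 21 the silyl ether
Product: 22 [(1S,2S)-2-ArB-1,4-dimethylcyclohex-3-en-1-yl]methanol
Conditions: Bu4NF, THF, 50 °C
Reagents that add atoms: none
Why: Fluoride-mediated desilylation; the acetal and MOM ether are inert to fluoride.

Step 13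
Reactants: 22 the primary alcohol
Product: 23 (1S,2R)-2-ArB-1,4-dimethylcyclohex-3-ene-1-carbaldehyde
Conditions: Dess–Martin periodinane, pyridine, CH2Cl2, 0 °C → rt
Reagents that add atoms: none
Why: Dess–Martin oxidation under buffered conditions that spare the dioxolane; the aldehyde has a quaternary α-carbon and cannot epimerise (the descriptor at the aryl-bearing carbon changes by priority only).

Step 14
Reactants: 23 the aldehyde
Product: 24 2-{5-[(1S,6R)-6-ethenyl-3,6-dimethylcyclohex-2-en-1-yl]-4-methoxy-2-(methoxymethoxy)phenyl}-1,3-dioxolane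
Conditions: Ph3PCH3Br, KOt-Bu, THF, 0 → 40 °C
Reagents that add atoms: methyltriphenylphosphonium bromide, C[P+](c1ccccc1)(c1ccccc1)c1ccccc1.[Br-]
Why: Wittig methylenation with the small, reactive non-stabilised ylide, which reaches the hindered non-enolisable aldehyde; no stereochemical issue arises.

Step 15
Reactants: 24 the vinyl compound
Product: 25 5-[(1S,6R)-6-ethenyl-3,6-dimethylcyclohex-2-en-1-yl]-2-hydroxy-4-methoxybenzaldehyde
Conditions: 3 M aq. HCl, THF, 45 °C
Reagents that add atoms: water, O
Why: Acid hydrolysis of the dioxolane and of the MOM acetal in one operation; dilute acid should not hydrate or shift the isolated alkenes.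

Step 16
Reactants: 25 the salicylaldehyde
Product: 27 6-[(1S,6R)-6-ethenyl-3,6-dimethylcyclohex-2-en-1-yl]-7-methoxy-2H-chromen-2-one, via aryl phosphoranylideneacetate 26 (not isolated)
Conditions: Ph3P=C=C=O, toluene, 100 °C
Reagents that add atoms: (triphenylphosphoranylidene)ketene, O=C=C=P(c1ccccc1)(c1ccccc1)c1ccccc1
Why: The same phenol addition and intramolecular Wittig lactone closure as in step 9, under neutral conditions that leave both alkenes and both stereocentres untouched.

Step 17
Reactants: 27 the vinyl coumarin; 16 6-bromo-7-methoxy-2H-chromen-2-one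
Product: 28 7-methoxy-6-[(E)-2-[(1R,2S)-2-(7-methoxy-2-oxo-2H-chromen-6-yl)-1,4-dimethylcyclohex-3-en-1-yl]ethenyl]-2H-chromen-2-one (CNP0415737.1)
Conditions: Pd(OAc)2 (5 mol%), P(o-tol)3 (12 mol%), Et3N, DMF, 100 °C
Reagents that add atoms: none
Why: Mizoroki–Heck reaction in which the aryl group adds to the unhindered terminal alkene carbon and syn β-hydride elimination can only take the benzylic hydrogen because C1 is quaternary, which gives the E-styrene; the trisubstituted ring alkene and the coumarin alkenes are much less reactive.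

## Compound list

1 | methyl propanoate | CCC(=O)OC | starting material
2 | methyl formate | COC=O | starting material
3 | methyl 2-methyl-3-oxopropanoate (racemic) | COC(=O)C(C)C=O | intermediate
4 | but-3-en-2-one | CC(=O)C=C | starting material
5 | methyl (2S)-2-formyl-2-methyl-5-oxohexanoate (not isolated) | COC(=O)[C@@](C=O)(C)CCC(C)=O | intermediate
6 | methyl (1S)-2-hydroxy-1-methyl-4-oxocyclohexane-1-carboxylate, both C2 epimers (not isolated) | COC(=O)[C@@]1(C)CCC(=O)CC1O | intermediate
7 | methyl (1S)-1-methyl-4-oxocyclohex-2-ene-1-carboxylate | COC(=O)[C@@]1(C)CCC(=O)C=C1 | intermediate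
8 | (4S)-4-(hydroxymethyl)-4-methylcyclohex-2-en-1-ol, both C1 epimers | OC[C@@]1(C)CCC(O)C=C1 | intermediate
9 | (4S)-4-(hydroxymethyl)-4-methylcyclohex-2-en-1-one | OC[C@@]1(C)CCC(=O)C=C1 | intermediate
10 | (4S)-4-({[tert-butyl(diphenyl)silyl]oxy}methyl)-4-methylcyclohex-2-en-1-one | CC(C)(C)[Si](c1ccccc1)(c1ccccc1)OC[C@@]1(C)CCC(=O)C=C1 | intermediate
11 | 2-hydroxy-4-methoxybenzaldehyde | COc1ccc(C=O)c(O)c1 | starting material
12 | 5-bromo-2-hydroxy-4-methoxybenzaldehyde | COc1cc(O)c(C=O)cc1Br | intermediate
13 | 5-bromo-4-methoxy-2-(methoxymethoxy)benzaldehyde | COCOc1cc(OC)c(Br)cc1C=O | intermediate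
14 | 2-[5-bromo-4-methoxy-2-(methoxymethoxy)phenyl]-1,3-dioxolane | COCOc1cc(OC)c(Br)cc1C1OCCO1 | intermediate
15 | 4-bromo-2-formyl-5-methoxyphenyl 2-(triphenyl-λ5-phosphanylidene)acetate (not isolated) | COc1cc(OC(=O)C=P(c2ccccc2)(c2ccccc2)c2ccccc2)c(C=O)cc1Br | intermediate
16 | 6-bromo-7-methoxy-2H-chromen-2-one | COc1cc2oc(=O)ccc2cc1Br | intermediate
17 | [5-(1,3-dioxolan-2-yl)-2-methoxy-4-(methoxymethoxy)phenyl]lithium (not isolated) | [Li]c1cc(C2OCCO2)c(OCOC)cc1OC | intermediate
18 | lithium bis[5-(1,3-dioxolan-2-yl)-2-methoxy-4-(methoxymethoxy)phenyl]cuprate (not isolated) | [Li+].COCOc1cc(OC)c([Cu-]c2cc(C3OCCO3)c(OCOC)cc2OC)cc1C1OCCO1 | intermediate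
19 | lithium (3S,4S)-4-({[tert-butyl(diphenyl)silyl]oxy}methyl)-3-[5-(1,3-dioxolan-2-yl)-2-methoxy-4-(methoxymethoxy)phenyl]-4-methylcyclohex-1-en-1-olate (not isolated) | CC(C)(C)[Si](c1ccccc1)(c1ccccc1)OC[C@@]1(C)CCC(O[Li])=C[C@@H]1c1cc(C2OCCO2)c(OCOC)cc1OC | intermediate
20 | (3S,4S)-4-({[tert-butyl(diphenyl)silyl]oxy}methyl)-3-[5-(1,3-dioxolan-2-yl)-2-methoxy-4-(methoxymethoxy)phenyl]-4-methylcyclohex-1-en-1-yl trifluoromethanesulfonate | CC(C)(C)[Si](c1ccccc1)(c1ccccc1)OC[C@@]1(C)CCC(OS(=O)(=O)C(F)(F)F)=C[C@@H]1c1cc(C2OCCO2)c(OCOC)cc1OC | intermediate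
21 | tert-butyl{[(1S,2S)-2-[5-(1,3-dioxolan-2-yl)-2-methoxy-4-(methoxymethoxy)phenyl]-1,4-dimethylcyclohex-3-en-1-yl]methoxy}diphenylsilane | CC(C)(C)[Si](c1ccccc1)(c1ccccc1)OC[C@@]1(C)CCC(C)=C[C@@H]1c1cc(C2OCCO2)c(OCOC)cc1OC | intermediate
22 | [(1S,2S)-2-[5-(1,3-dioxolan-2-yl)-2-methoxy-4-(methoxymethoxy)phenyl]-1,4-dimethylcyclohex-3-en-1-yl]methanol | OC[C@@]1(C)CCC(C)=C[C@@H]1c1cc(C2OCCO2)c(OCOC)cc1OC | intermediate
23 | (1S,2R)-2-[5-(1,3-dioxolan-2-yl)-2-methoxy-4-(methoxymethoxy)phenyl]-1,4-dimethylcyclohex-3-ene-1-carbaldehyde | O=C[C@@]1(C)CCC(C)=C[C@@H]1c1cc(C2OCCO2)c(OCOC)cc1OC | intermediate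
24 | 2-{5-[(1S,6R)-6-ethenyl-3,6-dimethylcyclohex-2-en-1-yl]-4-methoxy-2-(methoxymethoxy)phenyl}-1,3-dioxolane | C=C[C@@]1(C)CCC(C)=C[C@@H]1c1cc(C2OCCO2)c(OCOC)cc1OC | intermediate
25 | 5-[(1S,6R)-6-ethenyl-3,6-dimethylcyclohex-2-en-1-yl]-2-hydroxy-4-methoxybenzaldehyde | C=C[C@@]1(C)CCC(C)=C[C@@H]1c1cc(C=O)c(O)cc1OC | intermediate
26 | 4-[(1S,6R)-6-ethenyl-3,6-dimethylcyclohex-2-en-1-yl]-2-formyl-5-methoxyphenyl 2-(triphenyl-λ5-phosphanylidene)acetate (not isolated) | C=C[C@@]1(C)CCC(C)=C[C@@H]1c1cc(C=O)c(OC(=O)C=P(c2ccccc2)(c2ccccc2)c2ccccc2)cc1OC | intermediate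
27 | 6-[(1S,6R)-6-ethenyl-3,6-dimethylcyclohex-2-en-1-yl]-7-methoxy-2H-chromen-2-one | C=C[C@@]1(C)CCC(C)=C[C@@H]1c1cc2ccc(=O)oc2cc1OC | intermediate
28 | 7-methoxy-6-[(E)-2-[(1R,2S)-2-(7-methoxy-2-oxo-2H-chromen-6-yl)-1,4-dimethylcyclohex-3-en-1-yl]ethenyl]-2H-chromen-2-one | COc1cc2oc(=O)ccc2cc1/C=C/[C@@]1(C)CCC(C)=C[C@@H]1c1cc2ccc(=O)oc2cc1OC | target

## Step count

Total: 17 steps. Longest linear sequence: 13 steps (steps 1–5 and 10–17, from methyl propanoate); the aryl fragments branch in through steps 6–8 and 6, 9.

## Steps most likely to fail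

**Step 2 (annulation).** The enamine of a formyl ester is a push–pull alkene and a weak nucleophile. The Michael addition may therefore be slow, and a non-selective addition of the acidic formyl ester through its enol may erode the enantiomeric purity. The amine may also cleave the formyl group from the quaternary keto aldehyde (retro-Claisen) before the ring closes.

Fallback: the same cyclohexenone is built by an enantioselective Diels–Alder reaction instead of an annulation. This fallback sets out from commercial materials outside the route (none of 1–8 is used) and comes back at 9. 2-Methylpropenal and (E)-1-(dimethylamino)-3-(tert-butyldimethylsilyloxy)buta-1,3-diene are combined with a hydrogen-bonding 1-naphthyl-TADDOL catalyst in toluene at −80 °C, using the TADDOL enantiomer that gives the S quaternary carbon. This should give the endo adduct (1S,2R)-4-[(tert-butyldimethylsilyl)oxy]-2-(dimethylamino)-1-methylcyclohex-3-ene-1-carbaldehyde F1. LiAlH4 in Et2O reduces the aldehyde to [(1S,2R)-4-[(tert-butyldimethylsilyl)oxy]-2-(dimethylamino)-1-methylcyclohex-3-en-1-yl]methanol F2. HF in MeCN cleaves the silyl enol ether and eliminates the β-amino group to give 9.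

**Step 10 (cuprate addition and triflation).** The cuprate may discriminate poorly between CH3 and CH2OSi on the neighbouring quaternary carbon, giving the C6 epimer as well. The hindered β-carbon may react sluggishly, and the copper-bound enolate may be sulfonylated incompletely.

Fallback: catalyst control replaces substrate control. It sets out from 14 and 10 and comes back at 20. Aryllithium 17 (from 14 and t-BuLi) is transmetalated with ZnCl2 to [5-(1,3-dioxolan-2-yl)-2-methoxy-4-(methoxymethoxy)phenyl]zinc chloride F3. F3 is added to 10 with [RhCl(BINAP)]2 (3 mol% Rh) and Me3SiCl in THF at 20 °C, with the BINAP enantiomer matched to attack anti to CH2OSi. This should give tert-butyl{[(1S,2S)-2-ArB-1-methyl-4-(trimethylsilyloxy)cyclohex-3-en-1-yl]methoxy}diphenylsilane F4. MeLi in THF at 0 °C regenerates lithium enolate 19, and Comins' reagent converts it to 20.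

**Step 17 (Heck reaction).** Insertion of the alkene next to a quaternary carbon into the electron-rich, ortho-substituted aryl–palladium species may be slow, so that reduction of the aryl bromide and catalyst decomposition compete.

Fallback: olefin cross-metathesis instead of arylation. It sets out from 27 and 16 and comes back at 28. Bromide 16 is vinylated with potassium vinyltrifluoroborate (Pd(dppf)Cl2, Et3N, n-PrOH, 90 °C) to 6-ethenyl-7-methoxy-2H-chromen-2-one F5. F5 and 27 are joined with the second-generation Hoveyda–Grubbs catalyst, RuCl2(H2IMes)(=CH-C6H4-2-Oi-Pr), in CH2Cl2 at 40 °C with removal of ethene. The hindered alkene cannot homodimerise, so the E cross-product 28 should be favoured.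

## Further compounds

F1 | step 2 | (1S,2R)-4-[(tert-butyldimethylsilyl)oxy]-2-(dimethylamino)-1-methylcyclohex-3-ene-1-carbaldehyde | O=C[C@@]1(C)CCC(O[Si](C)(C)C(C)(C)C)=C[C@H]1N(C)C
F2 | step 2 | [(1S,2R)-4-[(tert-butyldimethylsilyl)oxy]-2-(dimethylamino)-1-methylcyclohex-3-en-1-yl]methanol | OC[C@@]1(C)CCC(O[Si](C)(C)C(C)(C)C)=C[C@H]1N(C)C
F3 | step 10 | [5-(1,3-dioxolan-2-yl)-2-methoxy-4-(methoxymethoxy)phenyl]zinc chloride | Cl[Zn]c1cc(C2OCCO2)c(OCOC)cc1OC
F4 | step 10 | tert-butyl{[(1S,2S)-2-[5-(1,3-dioxolan-2-yl)-2-methoxy-4-(methoxymethoxy)phenyl]-1-methyl-4-(trimethylsilyloxy)cyclohex-3-en-1-yl]methoxy}diphenylsilane | CC(C)(C)[Si](c1ccccc1)(c1ccccc1)OC[C@@]1(C)CCC(O[Si](C)(C)C)=C[C@@H]1c1cc(C2OCCO2)c(OCOC)cc1OC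
F5 | step 17 | 6-ethenyl-7-methoxy-2H-chromen-2-one | COc1cc2oc(=O)ccc2cc1C=C
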